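**Assumption:** 2‑(hydroxymethyl)cyclopent‑2‑en‑1‑one (1) and triformylmethane (10) are treated as catalogue chemicals; each is otherwise one known step away (Morita–Baylis–Hillman of cyclopentenone with formalin; Arnold formylation of bromoacetic acid).

## Retrosynthetic overview

1. The obvious routes (semi‑synthesis from a genipin‑type iridoid, or lactolisation of a cyclopentane 1,5‑dialdehyde) are avoided.
2. Target ⇐ C10 desilylation ⇐ C11 isovalerylation ⇐ chemoselective C11 aldehyde reduction ⇐ C1 isovalerylation of a 4‑formyl lactol.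
3. Key step: the whole dihydropyran (C1, O2, C3, C4, C11) is annulated in one photochemical operation (de Mayo [2+2] / retro‑aldol / lactolisation) of triformylmethane onto the C5=C9 bond of a fully oxygenated, enantiopure cyclopentene. This sets the cis ring fusion.
4. Cyclopentene ⇐ epoxide‑to‑allylic‑alcohol transposition ⇐ anti epoxidation of an (S)‑allylic acetate ⇐ CBS reduction of the 2‑(silyloxymethyl)cyclopentenone.
5. Ring order: the carbocycle is present from the start; the pyran ring is formed last (step 6).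

## Route

**Step 1**
Reactants: 1, 2‑(hydroxymethyl)cyclopent‑2‑en‑1‑one; 2, tert‑butyldimethylsilyl chloride
Product: 3, 2‑{[(tert‑butyldimethylsilyl)oxy]methyl}cyclopent‑2‑en‑1‑one
Conditions: TBSCl, imidazole, CH2Cl2, 0 °C → rt
Reagents that add atoms: TBSCl, CC(C)(C)[Si](C)(C)Cl
Why: Standard imidazole‑promoted silylation of the primary alcohol (future C10‑OH); no stereocentre is formed.

**Step 2**
Reactants: 3
Product: 4, (1S)‑2‑{[(tert‑butyldimethylsilyl)oxy]methyl}cyclopent‑2‑en‑1‑ol
Conditions: (R)‑Me‑CBS (15 mol %), BH3·SMe2, THF, −20 °C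
Reagents that add atoms: none
Why: Corey–Bakshi–Shibata 1,2‑reduction, in which the α‑substituted alkenyl arm is the large group, so the (R)‑catalyst gives the (S)‑carbinol (target C7).

**Step 3**
Reactants: 4; 5, acetic anhydride
Product: 6, (1S)‑2‑{[(tert‑butyldimethylsilyl)oxy]methyl}cyclopent‑2‑en‑1‑yl acetate
Conditions: Ac2O, pyridine, DMAP (cat.), CH2Cl2, 0 °C → rt
Reagents that add atoms: acetic anhydride, CC(=O)OC(C)=O
Why: DMAP‑catalysed acetylation installs the target's C7 acetate early, where it also serves as the non‑directing, face‑shielding group for step 4.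

**Step 4**
Reactants: 6; 7, m‑chloroperbenzoic acid
Product: 8, (1S,2S,5S)‑1‑{[(tert‑butyldimethylsilyl)oxy]methyl}‑6‑oxabicyclo[3.1.0]hexan‑2‑yl acetate (epoxide oxygen trans to the acetoxy group)
Conditions: mCPBA, NaHCO3, CH2Cl2, 0 °C → rt
Reagents that add atoms: mCPBA, OOC(=O)c1cccc(Cl)c1
Why: Prilezhaev epoxidation in which A(1,2) strain with the CH2OTBS group holds the OAc pseudo‑axial and no free OH is present to direct syn, so the peracid attacks anti to OAc and sets the C8–O bond trans to C7–OAc (target 8R); the minor syn epoxide is removed by chromatography.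

**Step 5**
Reactants: 8
Product: 9, (1S,2R)‑2‑{[(tert‑butyldimethylsilyl)oxy]methyl}‑2‑hydroxycyclopent‑3‑en‑1‑yl acetate (tertiary OH trans to OAc, CH2OTBS cis to OAc)
Conditions: PhSeSePh, NaBH4, EtOH, rt; then THF, 30 % H2O2, pyridine, 0 °C → rt (one pot, hydroxy‑selenide not isolated)
Reagents that add atoms: none
Why: Sharpless–Lauer epoxide‑to‑allylic‑alcohol transposition, in which PhSe⁻ opens the epoxide at the secondary carbon with the C8–O bond untouched, and selenoxide syn‑elimination can only go toward the ring CH2 (C8 has no H), giving the C5=C9 alkene with C8 retained.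

**Step 6 (key step)**
Reactants: 9; 10, triformylmethane (2‑formylmalonaldehyde, present as its H‑bonded enol)
Product: 11, (1R,4aS,6S,7R,7aS)‑7‑{[(tert‑butyldimethylsilyl)oxy]methyl}‑4‑formyl‑1,7‑dihydroxy‑1,4a,5,6,7,7a‑hexahydrocyclopenta[c]pyran‑6‑yl acetate (cis‑fused lactol; 1‑OH on the same face as H‑4a/H‑7a, anomers equilibrate)
Conditions: 10 (2 equiv, portionwise), hν (450 W medium‑pressure Hg, Corex), degassed CH2Cl2, 0 °C, to ~60 % conversion; then rt in the dark; SiO2; recover 9
Reagents that add atoms: triformylmethane, O=CC(C=O)C=O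
Why: Proposed new method: a de Mayo photoannulation in which the enol C=C of 10 adds [2+2] (triplet) to the cyclopentene, the cyclobutanol retro‑aldolises to a cis‑1,2‑disubstituted cyclopentane (CHO on C9, CH(CHO)2 on C5), and the malondialdehyde enol closes onto the aldehyde to give the lactol; the bulky C(CHO)2 terminus bonds to the alkene carbon remote from the quaternary centre, and addition occurs on the face of the small, H‑bond‑donating tertiary OH (anti to CH2OTBS and OAc), which sets 4aS,7aS; the closest known reaction is the photoannulation of methyl diformylacetate with substituted cyclopentenes used in classical iridoid synthesis.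

**Step 7**
Reactants: 11; 12, isovaleric (3‑methylbutanoic) anhydride
Product: 13, (1S,4aS,6S,7R,7aS)‑6‑acetoxy‑7‑{[(tert‑butyldimethylsilyl)oxy]methyl}‑4‑formyl‑7‑hydroxy‑1,4a,5,6,7,7a‑hexahydrocyclopenta[c]pyran‑1‑yl 3‑methylbutanoate
Conditions: (iPrCH2CO)2O (1.3 equiv), pyridine, DMAP (cat.), CH2Cl2, −20 → 0 °C
Reagents that add atoms: isovaleric anhydride, CC(C)CC(=O)OC(=O)CC(C)C
Why: Anomeric O‑acylation in which the lactol anomers equilibrate and the equatorial 1β‑OH (trans to C8, H‑1/H‑7a trans‑diaxial, as in acylation of genipin‑type lactols) reacts fastest to give the 1S acyl acetal, while the hindered tertiary OH is inert.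

**Step 8**
Reactants: 13
Product: 14, (1S,4aS,6S,7R,7aS)‑6‑acetoxy‑7‑{[(tert‑butyldimethylsilyl)oxy]methyl}‑7‑hydroxy‑4‑(hydroxymethyl)‑1,4a,5,6,7,7a‑hexahydrocyclopenta[c]pyran‑1‑yl 3‑methylbutanoate
Conditions: NaBH4, CeCl3·7H2O, THF/MeOH (4:1), −78 °C, 20 min; cold pH 7 buffer quench; used directly
Reagents that add atoms: none
Why: Luche 1,2‑reduction of the vinylogous‑formate aldehyde, which is chemoselective at −78 °C over the acetate and the acyl acetal; no stereocentre is formed.

**Step 9**
Reactants: 14; 12, isovaleric anhydride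
Product: 15, (1S,4aS,6S,7R,7aS)‑6‑acetoxy‑7‑{[(tert‑butyldimethylsilyl)oxy]methyl}‑7‑hydroxy‑4‑{[(3‑methylbutanoyl)oxy]methyl}‑1,4a,5,6,7,7a‑hexahydrocyclopenta[c]pyran‑1‑yl 3‑methylbutanoate
Conditions: (iPrCH2CO)2O (1.2 equiv), Et3N, DMAP (cat.), CH2Cl2, 0 °C
Reagents that add atoms: isovaleric anhydride, CC(C)CC(=O)OC(=O)CC(C)C
Why: DMAP‑catalysed acylation of the primary allylic alcohol under basic, non‑ionising conditions; the tertiary 8‑OH is too hindered to compete.

**Step 10**
Reactants: 15
Product: 16, (1S,4aS,6S,7R,7aS)‑6‑acetoxy‑7‑hydroxy‑7‑(hydroxymethyl)‑4‑{[(3‑methylbutanoyl)oxy]methyl}‑1,4a,5,6,7,7a‑hexahydrocyclopenta[c]pyran‑1‑yl 3‑methylbutanoate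
Conditions: HF·pyridine, pyridine, THF, 0 °C → rt; NaHCO3 work‑up
Reagents that add atoms: none
Why: Buffered fluoride desilylation of the primary TBS ether, where the non‑basic medium suppresses 7→10 acetyl migration and the acid‑labile enol ether / acyl acetal tolerates pyridine‑buffered HF.

## Compound list

1 | 2‑(hydroxymethyl)cyclopent‑2‑en‑1‑one | O=C1CCC=C1CO | starting material
2 | tert‑butyldimethylsilyl chloride | CC(C)(C)[Si](C)(C)Cl | starting material (reagent)
3 | 2‑{[(TBS)oxy]methyl}cyclopent‑2‑en‑1‑one | O=C1CCC=C1CO[Si](C)(C)C(C)(C)C | intermediate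
4 | (1S)‑2‑{[(TBS)oxy]methyl}cyclopent‑2‑en‑1‑ol | O[C@H]1CCC=C1CO[Si](C)(C)C(C)(C)C | intermediate
5 | acetic anhydride | CC(=O)OC(C)=O | starting material (reagent)
6 | (1S)‑2‑{[(TBS)oxy]methyl}cyclopent‑2‑en‑1‑yl acetate | CC(=O)O[C@H]1CCC=C1CO[Si](C)(C)C(C)(C)C | intermediate
7 | m‑chloroperbenzoic acid | OOC(=O)c1cccc(Cl)c1 | starting material (reagent)
8 | (1S,2S,5S)‑1‑{[(TBS)oxy]methyl}‑6‑oxabicyclo[3.1.0]hexan‑2‑yl acetate | CC(=O)O[C@H]1CC[C@@H]2O[C@]12CO[Si](C)(C)C(C)(C)C | intermediate
9 | (1S,2R)‑2‑{[(TBS)oxy]methyl}‑2‑hydroxycyclopent‑3‑en‑1‑yl acetate | CC(=O)O[C@H]1CC=C[C@@]1(O)CO[Si](C)(C)C(C)(C)C | intermediate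
10 | triformylmethane (2‑formylmalonaldehyde) | O=CC(C=O)C=O | starting material
11 | (1R,4aS,6S,7R,7aS)‑4‑formyl‑1,7‑dihydroxy‑7‑(TBSO‑methyl)‑hexahydrocyclopenta[c]pyran‑6‑yl acetate | CC(=O)O[C@H]1C[C@@H]2C(C=O)=CO[C@@H](O)[C@@H]2[C@@]1(O)CO[Si](C)(C)C(C)(C)C | intermediate
12 | isovaleric anhydride | CC(C)CC(=O)OC(=O)CC(C)C | starting material (reagent)
13 | C1 isovalerate, C4 aldehyde | CC(=O)O[C@H]1C[C@@H]2C(C=O)=CO[C@@H](OC(=O)CC(C)C)[C@@H]2[C@@]1(O)CO[Si](C)(C)C(C)(C)C | intermediate
14 | C1 isovalerate, C11 alcohol | CC(=O)O[C@H]1C[C@@H]2C(CO)=CO[C@@H](OC(=O)CC(C)C)[C@@H]2[C@@]1(O)CO[Si](C)(C)C(C)(C)C | intermediate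
15 | 10‑O‑TBS derivative of the target | CC(=O)O[C@H]1C[C@@H]2C(COC(=O)CC(C)C)=CO[C@@H](OC(=O)CC(C)C)[C@@H]2[C@@]1(O)CO[Si](C)(C)C(C)(C)C | intermediate
16 | (1S,4aS,6S,7R,7aS)‑6‑acetoxy‑7‑hydroxy‑7‑(hydroxymethyl)‑4‑{[(3‑methylbutanoyl)oxy]methyl}‑1,4a,5,6,7,7a‑hexahydrocyclopenta[c]pyran‑1‑yl 3‑methylbutanoate | CC(=O)O[C@H]1C[C@@H]2C(COC(=O)CC(C)C)=CO[C@@H](OC(=O)CC(C)C)[C@@H]2[C@@]1(O)CO | target

## Summary

Total steps: 10. Longest linear sequence: 10 (from 1).

Steps most likely to fail, with fallbacks: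

1. **Step 6 (photoannulation).** Risks are regio‑ and facial selectivity, the acidity of 10, and photolability of the enal product. Fallback: invert the ring order. Build the cyclopentene onto a preformed pyran by phosphine‑catalysed (Lu‑type) [3+2] annulation of ethyl 2,3‑butadienoate with an enantiopure 6‑acyloxy‑2H‑pyran‑3(6H)‑one (Achmatowicz enone). Then epoxidise the resulting C7=C8 alkene on the convex face and open at C8 with inversion to install the 7β,8α,10‑triol.

2. **Step 4 (anti epoxidation; dr may be modest with an acetate).** Fallback: replace steric control with directed epoxidation plus inversion. Make the (R)‑alcohol with (S)‑CBS, run VO(acac)2/TBHP syn‑epoxidation on the free alcohol, then Mitsunobu inversion at C7 with acetic acid to reach the same epoxy acetate 8.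

3. **Step 7 (C1 acylation of a base‑sensitive lactol‑enal; β‑selectivity, ring‑opened enol acylation).** Fallback: use methyl diformylacetate as the photo‑partner to obtain a robust genipin‑type lactol ester. Mask C1 as a TES acetal, reduce with DIBAL (C4 ester and C7 acetate), isovalerylate C11 selectively, re‑acetylate C7, then unmask and acylate C1 last in the absence of the enal.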